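**Assumption (one line):** iridoid numbering is used in the text (C1 acetal, O2, C3=C4, C5/C9 ring fusion, C7/C8 carbinols, C10 = CH2OAc, C11 = CH2O‑isovaleryl); the target is (1S,5S,7S,8R,9S), i.e. H‑5, H‑9, 1‑O‑acyl, 7‑OH and C10 on one face (β) and 8‑OH on the other (α).

## Retrosynthetic overview

1. Disconnect C4–C11 last: enol triflate + (isovaleryloxymethyl)stannane (new Pd/Cu acyloxymethyl coupling), because the enol‑ether allylic ester is acid‑ and Lewis‑acid‑labile.
2. 7β‑OH / 8α‑OH / 10‑OAc come from the β‑epoxide of the C7=C8 allylic acetate, opened anti at tertiary C8 with acetate relay.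
3. C10 alcohol comes from a tert‑butyl enoate (hydride‑free towards the C1 acyl acetal); the enol triflate comes from the C4 ketone.
4. The cyclopentene ring is formed second, by phosphine‑catalysed [3+2] of an (S)‑6‑acyloxypyranone with tert‑butyl allenoate (C1 controls C5 and C9).
5. The pyran ring is formed first, by Achmatowicz rearrangement of furfuryl alcohol; C1 is set by dynamic kinetic acylation that installs the final isovalerate at the outset.

## Route

**Step 1**
Reactants: 1 furfuryl alcohol
Product: 2 (±)-6-hydroxy-2H-pyran-3(6H)-one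
Conditions: NBS, NaHCO3, NaOAc, THF/H2O (4:1), 0 °C
Reagents that add atoms: water, O
Why: Achmatowicz oxidative ring expansion (furan oxidation, ring opening to the cis‑enedione, lactolisation by the CH2OH oxygen); the lactol carbon is configurationally labile, so no stereocentre is fixed yet.

**Step 2**
Reactants: 2; 3 isovaleric anhydride
Product: 4 (2S)-5-oxo-5,6-dihydro-2H-pyran-2-yl 3-methylbutanoate
Conditions: (S)-benzotetramisole (5 mol %), i‑Pr2NEt, CHCl3, 0 °C (formation of ester 4 assumed (S)‑selective; use (R)‑BTM if the sense is opposite)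
Reagents that add atoms: none beyond 3
Why: Isothiourea‑catalysed dynamic kinetic resolution by enantioselective acyl transfer: the lactol enantiomers interconvert by ring opening while the chiral N‑acyl isothiouronium acylates only the (R)‑lactol, setting C1 with its final isovalerate (the ester is (S) through a change in CIP priorities, with no inversion).

**Step 3**
Reactants: 5 tert‑butyl (triphenylphosphoranylidene)acetate; 6 acetyl chloride
Product: 7 tert‑butyl buta-2,3-dienoate
Conditions: Et3N, CH2Cl2, 0 °C → rt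
Reagents that add atoms: none
Why: Wittig olefination of ketene (generated in situ from AcCl/Et3N) by the stabilised ylide gives the allenoate; no stereocentre.

**Step 4**
Reactants: 4; 7
Product: 8 tert‑butyl (1S,4aS,7aS)-1-(3-methylbutanoyloxy)-4-oxo-1,3,4,4a,5,7a-hexahydrocyclopenta[c]pyran-7-carboxylate
Conditions: PPh3 (10 mol %), toluene, rt
Reagents that add atoms: none
Why: Lu phosphine‑catalysed [3+2] annulation: the allenoate zwitterion adds through its ester‑bearing carbon to the enone β‑carbon anti to the C1 acyloxy group and the enolate closes the ring cis, setting C9 and C5 (H‑9 and H‑5 cis to the 1‑O‑acyl group).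

**Step 5**
Reactants: 8
Product: 9 tert‑butyl (1S,4aS,7aS)-1-(3-methylbutanoyloxy)-4-(trifluoromethanesulfonyloxy)-1,4a,5,7a-tetrahydrocyclopenta[c]pyran-7-carboxylate
Conditions: KHMDS, THF, −78 °C; then PhNTf2, −78 → −40 °C
Reagents that add atoms: N‑phenyl‑bis(trifluoromethanesulfonimide), O=S(=O)(N(c1ccccc1)S(=O)(=O)C(F)(F)F)C(F)(F)F
Why: Kinetic enolate O‑triflation: the bulky base removes a proton from the unhindered O–CH2 (C3) rather than the ring‑fusion methine, giving the C3=C4 enol triflate; the esters and acyl acetal are not enolised at −78 °C and no stereocentre changes.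

**Step 6**
Reactants: 9
Product: 10 (1S,4aS,7aS)-1-(3-methylbutanoyloxy)-4-(trifluoromethanesulfonyloxy)-1,4a,5,7a-tetrahydrocyclopenta[c]pyran-7-carboxylic acid
Conditions: TFA/CH2Cl2 (1:3), 0 °C → rt
Reagents that add atoms: none
Why: Acidolysis of the tert‑butyl ester (loss of isobutene); the electron‑poor enol triflate and the acyl acetal tolerate anhydrous TFA.

**Step 7**
Reactants: 10
Product: 11 (1S,4aS,7aS)-7-(hydroxymethyl)-4-(trifluoromethanesulfonyloxy)-1,4a,5,7a-tetrahydrocyclopenta[c]pyran-1-yl 3-methylbutanoate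
Conditions: i‑BuOCOCl, N‑methylmorpholine, THF, −15 °C; then NaBH4, H2O, −15 → 0 °C
Reagents that add atoms: none
Why: Mixed‑anhydride activation and borohydride 1,2‑reduction convert only the acid to the allylic alcohol; the isovalerate acyl acetal and vinyl triflate are inert to NaBH4 at this temperature.

**Step 8**
Reactants: 11
Product: 12 (1S,4aS,6S,7S,7aS)-6,7-epoxy-7-(hydroxymethyl)-4-(trifluoromethanesulfonyloxy)-1,4a,5,6,7,7a-hexahydrocyclopenta[c]pyran-1-yl 3-methylbutanoate (7β,8β‑epoxide, O cis to H‑5/H‑9)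
Conditions: Ti(Oi‑Pr)4 (10 mol %), L‑(+)‑DIPT (12 mol %), t‑BuOOH, 4 Å MS, CH2Cl2, −20 °C
Reagents that add atoms: tert‑butyl hydroperoxide, CC(C)(C)OO
Why: Katsuki–Sharpless asymmetric epoxidation: L‑(+)‑tartrate delivers oxygen to the C7=C8 face syn to H‑5/H‑9, which is also the convex face of the cis‑fused bicycle (matched), setting C7 (S) and C8 (S); the enol triflate alkene is not an allylic alcohol and is untouched.

**Step 9**
Reactants: 12
Product: 13 (1S,4aS,6S,7S,7aS)-7-(acetoxymethyl)-6,7-epoxy-4-(trifluoromethanesulfonyloxy)-1,4a,5,6,7,7a-hexahydrocyclopenta[c]pyran-1-yl 3-methylbutanoate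
Conditions: Ac2O, pyridine, DMAP (cat.), CH2Cl2, 0 °C
Reagents that add atoms: acetic anhydride, CC(=O)OC(C)=O
Why: DMAP‑catalysed acetylation of the only free hydroxyl installs the C10 acetate that is both a target substituent and the relay group for the next step.

**Step 10**
Reactants: 13
Product: 14 (1S,4aS,6S,7R,7aS)-7-(acetoxymethyl)-6,7-dihydroxy-4-(trifluoromethanesulfonyloxy)-1,4a,5,6,7,7a-hexahydrocyclopenta[c]pyran-1-yl 3-methylbutanoate
Conditions: HClO4 (cat.), THF/H2O (4:1), 0 °C; NaHCO3; then Et3N (0.1 equiv), CH2Cl2, rt, brief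
Reagents that add atoms: water, O
Why: Neighbouring‑group‑assisted acid opening of the trisubstituted epoxide: the C10 acetate carbonyl (5‑exo) and/or water attacks tertiary C8 from the α‑face with inversion while the epoxide oxygen stays on C7 (β), and hydrolysis of the dioxolan‑2‑ylium followed by acetyl migration to the primary oxygen gives the 7β‑OH/8α‑OH/10‑OAc array (C8 now R, C7 still S).

**Step 11**
Reactants: 15 (tributylstannyl)methanol; 3 isovaleric anhydride
Product: 16 (tributylstannyl)methyl 3-methylbutanoate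
Conditions: Et3N, DMAP (cat.), CH2Cl2, 0 °C → rt
Reagents that add atoms: none beyond 3
Why: Simple DMAP‑catalysed O‑acylation of the primary stannyl carbinol.

**Step 12**
Reactants: 14; 16
Product: 17 target, [(1S,4aS,6S,7R,7aS)-7-(acetoxymethyl)-6,7-dihydroxy-1-(3-methylbutanoyloxy)-1,4a,5,6,7,7a-hexahydrocyclopenta[c]pyran-4-yl]methyl 3-methylbutanoate
Conditions: Pd2(dba)3 (2.5 mol %), AsPh3 (20 mol %), CuI (20 mol %), LiCl, NMP, 23–40 °C
Reagents that add atoms: none beyond 16
Why: Proposed new method: Pd/Cu‑cocatalysed Stille‑type transfer of an intact acyloxymethyl group to a cyclic α‑alkoxy enol triflate — Pd(0)/AsPh3 inserts into C4–OTf (LiCl gives vinyl–Pd–Cl), the ester carbonyl of 16 chelates Cu(I) so the CH2O2CR group rather than butyl moves Sn→Cu→Pd, and C(sp2)–C(sp3) reductive elimination (no β‑H on the transferred carbon) forms C4–C11 with the isovalerate already attached; the weak donor ligand and low temperature disfavour Pd(0) ionisation of the product allylic ester, and the neutral, hydride‑free conditions spare the acyl acetal, the acetate and the free diol; closest known reaction type is Stille hydroxymethylation/alkoxymethylation of vinyl triflates with Bu3SnCH2OH/Bu3SnCH2OR and copper‑assisted coupling of α‑heteroatom alkylstannanes; no stereocentre is created.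

## Compound list

1 | furfuryl alcohol | OCc1ccco1 | starting material
2 | (±)-6-hydroxy-2H-pyran-3(6H)-one | O=C1COC(O)C=C1 | intermediate
3 | isovaleric (3-methylbutanoic) anhydride | CC(C)CC(=O)OC(=O)CC(C)C | starting material
4 | (2S)-5-oxo-5,6-dihydro-2H-pyran-2-yl 3-methylbutanoate | O=C1C=C[C@H](OC(=O)CC(C)C)OC1 | intermediate
5 | tert‑butyl (triphenylphosphoranylidene)acetate | CC(C)(C)OC(=O)C=P(c1ccccc1)(c1ccccc1)c1ccccc1 | starting material
6 | acetyl chloride | CC(Cl)=O | starting material
7 | tert‑butyl buta-2,3-dienoate | C=C=CC(=O)OC(C)(C)C | intermediate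
8 | tert‑butyl (1S,4aS,7aS)-1-(3-methylbutanoyloxy)-4-oxo-1,3,4,4a,5,7a-hexahydrocyclopenta[c]pyran-7-carboxylate | CC(C)(C)OC(=O)C1=CC[C@H]2[C@@H]1[C@H](OC(=O)CC(C)C)OCC2=O | intermediate
9 | tert‑butyl (1S,4aS,7aS)-1-(3-methylbutanoyloxy)-4-(triflyloxy)-1,4a,5,7a-tetrahydrocyclopenta[c]pyran-7-carboxylate | CC(C)(C)OC(=O)C1=CC[C@H]2[C@@H]1[C@H](OC(=O)CC(C)C)OC=C2OS(=O)(=O)C(F)(F)F | intermediate
10 | (1S,4aS,7aS)-1-(3-methylbutanoyloxy)-4-(triflyloxy)-1,4a,5,7a-tetrahydrocyclopenta[c]pyran-7-carboxylic acid | OC(=O)C1=CC[C@H]2[C@@H]1[C@H](OC(=O)CC(C)C)OC=C2OS(=O)(=O)C(F)(F)F | intermediate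
11 | (1S,4aS,7aS)-7-(hydroxymethyl)-4-(triflyloxy)-1,4a,5,7a-tetrahydrocyclopenta[c]pyran-1-yl 3-methylbutanoate | OCC1=CC[C@H]2[C@@H]1[C@H](OC(=O)CC(C)C)OC=C2OS(=O)(=O)C(F)(F)F | intermediate
12 | (1S,4aS,6S,7S,7aS)-6,7-epoxy-7-(hydroxymethyl)-4-(triflyloxy)-hexahydrocyclopenta[c]pyran-1-yl 3-methylbutanoate (β‑epoxide) | OC[C@@]1(O3)[C@H]2[C@H](OC(=O)CC(C)C)OC=C(OS(=O)(=O)C(F)(F)F)[C@H]2C[C@@H]13 | intermediate
13 | (1S,4aS,6S,7S,7aS)-7-(acetoxymethyl)-6,7-epoxy-4-(triflyloxy)-hexahydrocyclopenta[c]pyran-1-yl 3-methylbutanoate | CC(=O)OC[C@@]1(O3)[C@H]2[C@H](OC(=O)CC(C)C)OC=C(OS(=O)(=O)C(F)(F)F)[C@H]2C[C@@H]13 | intermediate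
14 | (1S,4aS,6S,7R,7aS)-7-(acetoxymethyl)-6,7-dihydroxy-4-(triflyloxy)-hexahydrocyclopenta[c]pyran-1-yl 3-methylbutanoate | CC(=O)OC[C@]1(O)[C@H]2[C@H](OC(=O)CC(C)C)OC=C(OS(=O)(=O)C(F)(F)F)[C@H]2C[C@@H]1O | intermediate
15 | (tributylstannyl)methanol | CCCC[Sn](CCCC)(CCCC)CO | starting material
16 | (tributylstannyl)methyl 3-methylbutanoate | CCCC[Sn](CCCC)(CCCC)COC(=O)CC(C)C | intermediate
17 | target (CID42638123) | CC(=O)OC[C@]1(O)[C@H]2[C@H](OC(=O)CC(C)C)OC=C(COC(=O)CC(C)C)[C@H]2C[C@@H]1O | target

## Summary

**Total steps:** 12 (including two one‑step reagent preparations, Steps 3 and 11).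
**Longest linear sequence:** 10 steps (1 → 2 → 4 → 8 → 9 → 10 → 11 → 12 → 13 → 14 → 17).

**Three steps most likely to fail, with fallbacks**

- **Step 12 (proposed new coupling).** Risks are slow transfer of the acyloxymethyl group or Pd‑mediated ionisation of the product allylic ester. Fallback (known chemistry): Stille hydroxymethylation of 14 with 15 (Pd(PPh3)4, LiCl, dioxane, 90 °C) to the C11 allylic alcohol, then primary‑selective isovalerylation with 3 (2,4,6‑collidine, cat. DMAP, −40 °C). The hindered secondary and tertiary hydroxyls stay free.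
- **Step 5 (regiochemistry of enol triflation, C3 versus C5).** Fallback: drop kinetic enolate trapping and set the regiochemistry thermodynamically. Form the ring‑oxygen‑conjugated C3=C4 silyl enol ether by soft enolisation (TMSOTf, Et3N), then convert it regiospecifically into the enol nonaflate by fluoride‑triggered sulfonyl transfer (NfF, cat. Bu4NF). The nonaflate is carried through Steps 6–12 in the same way.
- **Step 10 (epoxide opening: regio/stereo fidelity and final position of the acetyl group).** Fallback: reverse the order of events. Hydrolyse the free epoxy alcohol 12 (cat. HClO4, THF/H2O) to the 7β,8α,10‑triol by direct anti attack of water at C8. Then acetylate the primary hydroxyl selectively (AcCl, 2,4,6‑collidine, −78 °C, or lipase/vinyl acetate) to reach 14 without the acetate relay.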